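Flasks elm and oak hold the same amounts of X and Q and stop at different times, and the average chain is the X reacted divided by the number of chains.

- elm: X 20 mM; Q 58 µM; time 15 min
- oak: X 20 mM; Q 58 µM; time 4.0 min

    Q → 2 L (k1 = 0.0023 s⁻¹)
    X + L → J + E (k2 = 1.5 × 10⁶ M⁻¹ s⁻¹)
    X + J → E + J, rate k3*[J]*[X] (k3 = 21000 M⁻¹ s⁻¹)
    2 J → J2 (k4 = 3.0 × 10⁶ M⁻¹ s⁻¹)

- a step written with two of one species runs at k times the square of its concentration and takes two of it each time
- the average divides the monomer in chains by the number of chains, living and dead together; two radicals that join make one chain
- run time (elm): 15 min

* which of the two ends with the longer chains by the average number of monomer units in a chain (living and dead chains, two that joined counted as one) ("neither" if they lie within 10%) (elm / oak / neither)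
* average number of monomer units in a chain (living and dead chains, two that joined counted as one) at the end, elm
* average number of monomer units in a chain (living and dead chains, two that joined counted as one) at the end, oak

I reckon in logarithms of [X]. L meets X at 30000 s⁻¹, much faster than Q breaks at 0.0023 s⁻¹, so I pass L straight on to J. Making and joining of J balance (a quasi-steady state), so [J] is the root of 0.0023 s⁻¹ times [Q] over 3.0 × 10⁶ M⁻¹ s⁻¹, which is 2.11 × 10⁻⁴ mM at the start. That is far below the charge of Q. Each Q broken gives two J, and two J join into one chain, so I count chains as Q spent: 87.4% of the charge in elm, 42.4% in oak.

X then decays as a pseudo-first-order species at 0.00443 s⁻¹. Holding [J] there, ln[X] drops by 3.99 in elm, or 1.73 powers of ten, and by 1.06 in oak. The lengths come to 387 for elm and 532 for oak, and I commit to oak.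

The weak link is the constant [J]: the half-life of Q is 5.02 min, elm runs longer than that, and [J] follows the root of [Q]. Integrating that root gives the reach, the drop in ln[X] if Q breaks to its end, 3.85. By any time, the share of the reach used is one less the root of the fraction of Q left: 64.5% in elm, 24.1% in oak. The lengths become 362 and 492.

The forecast names oak, with 362 for elm and 489 for oak, on the ground that “elm's late, monomer-starved radicals add many short chains”.

The simulation gives oak, with 362 in elm and 491 in oak.

Equal charges give both flasks the same reach, and the gap comes from the time: oak given elm's time falls from 491 to 362, and that run would turn the forecast wrong. The reach puts the X left once Q has broken to its end at 2.13% of the charge, and elm holds 2.03% at 150 min.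

A neighbouring flask is oak with 0.023 mM of Q. Its reach goes with the root of the charge of Q, to 2.42, so X should stand at 55.7% of its charge and the length at 908. The computed flask gives 55.8% and 902.

All constants stand for no real mixture; what happens was integrated by code.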